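## Retrosynthetic overview

1. The sulfate comes from the primary alcohol. The side chain–lactam C(sp3)–C(sp2) bond comes from a B-alkyl Suzuki coupling of a terminal alkene with a 3-bromo-lactam, itself made in two steps from 3-methylbutan-1-amine.
2. The side-chain stereocentre comes from a chiral-amine-controlled α-allylation of the decalin butanal, reduced in situ.
3. The butanal comes from a C-1 allyl group (cross-metathesis with acrolein, then hydrogenation). The same hydrogenation sets the C-2 methyl via an exocyclic methylene made from the C-2 ketone.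
4. The quaternary C-1 and the Δ8(8a) alkene come from a deconjugative α-allylation of a bicyclic enone.
5. Ring order: ring B is bought (cyclohexenone); ring A is closed onto it by a new IDPi-catalysed asymmetric dienol-terminated cationic cyclization that sets the first stereocentre; the lactam ring is made separately.

Assumption: compound 1 is taken as commercial (otherwise one step from 2-methylcyclohexane-1,3-dione), the target is isolated as the free hydrogen sulfate drawn, and the catalyst enantiomers in steps 2 and 7 are assigned by model and would be switched to the antipode if the observed sense is opposite.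

Bicycle locants (C-1, C-2, C-4a, C-8, C-8a) follow naphthalene numbering.

## Route

Step 1
Reactants: 1 3-ethoxy-2-methylcyclohex-2-en-1-one; 2 5-bromo-2-methylpent-2-ene
Product: 4 2-methyl-3-(4-methylpent-3-en-1-yl)cyclohex-2-en-1-one, via carbinol adduct 3 (not isolated)
Conditions: 2, Mg, THF, 40 °C; then 1, 0 °C → rt; then 1 M HCl, rt
Reagents that add atoms: 5-bromo-2-methylpent-2-ene (CC(C)=CCCBr)
Why: Stork–Danheiser enone transposition: Grignard 1,2-addition to the vinylogous ester, then acid hydrolysis with loss of ethanol gives the 3-alkyl enone; no stereocentre is formed.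

Step 2
Reactants: 4 2-methyl-3-(4-methylpent-3-en-1-yl)cyclohex-2-en-1-one
Product: 6 (4aS)-1,5,5-trimethyl-4,4a,5,6,7,8-hexahydronaphthalen-2(3H)-one, via endocyclic dienol 5 (not isolated)
Conditions: (S,S)-IDPi (confined N-triflyl imidodiphosphorimidate Brønsted acid, 5 mol%), (CF3)3COH/CH2Cl2, −20 °C → rt, quenched (Et3N) at full conversion
Reagents that add atoms: none
Why: Proposed new method: catalytic asymmetric dienol-terminated cation–olefin cyclization, in which the strong confined acid tautomerizes the enone to dienol 5 (the exocyclic dienol is unproductive and reverts), protonation of the isopropylidene CH inside the chiral ion pair and 6-endo chair closure of the tertiary cation onto the dienol γ-carbon gives the O-protonated enone directly (α-attack would join two quaternary carbons, and enone-initiated closure would need a four-membered ring or a secondary cation), and the anion's discrimination of the γ-carbon faces sets C-4a (S) while closing ring A; the closest known reaction types are IDPi-catalysed protonation-initiated asymmetric polyene cyclizations and the acid-mediated pseudoionone-to-ionone and β-keto-ester-terminated cyclizations.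

Step 3
Reactants: 6 (4aS)-1,5,5-trimethyl-4,4a,5,6,7,8-hexahydronaphthalen-2(3H)-one; 7 allyl bromide
Product: 9 (1S,4aS)-1,5,5-trimethyl-1-(prop-2-en-1-yl)-3,4,4a,5,6,7-hexahydronaphthalen-2(1H)-one, via potassium dienolate 8 (not isolated)
Conditions: KOt-Bu (1.1 equiv), t-BuOH/THF, 0 °C, 10 min; allyl bromide, 0 °C → rt
Reagents that add atoms: allyl bromide (C=CCBr)
Why: Deconjugative α-alkylation of the heteroannular extended dienolate: axial attack at C-1 through a chair-like transition state on the face of the axial 4a-H puts the allyl group cis to 4a-H (1S) and moves the alkene to C-8=C-8a.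

Step 4
Reactants: 9 (1S,4aS)-1,5,5-trimethyl-1-(prop-2-en-1-yl)-3,4,4a,5,6,7-hexahydronaphthalen-2(1H)-one; 10 methyltriphenylphosphonium bromide
Product: 11 (1R,4aS)-1,5,5-trimethyl-2-methylidene-1-(prop-2-en-1-yl)-1,2,3,4,4a,5,6,7-octahydronaphthalene
Conditions: Ph3PCH3Br, KOt-Bu, THF, 0 → 60 °C
Reagents that add atoms: methyltriphenylphosphonium bromide (C[P+](c1ccccc1)(c1ccccc1)c1ccccc1.[Br-])
Why: Wittig methylenation of the hindered ketone, whose quaternary α-carbon cannot epimerize; the temperature is kept at or below 60 °C to avoid Cope rearrangement of the 1,5-diene.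

Step 5
Reactants: 11 (1R,4aS)-1,5,5-trimethyl-2-methylidene-1-(prop-2-en-1-yl)-1,2,3,4,4a,5,6,7-octahydronaphthalene; 12 acrolein
Product: 13 (2E)-4-[(1R,4aS)-1,5,5-trimethyl-2-methylidene-1,2,3,4,4a,5,6,7-octahydronaphthalen-1-yl]but-2-enal
Conditions: Hoveyda–Grubbs II (3 mol%), acrolein (4 equiv), CH2Cl2, 40 °C
Reagents that add atoms: acrolein (C=CC=O)
Why: Olefin cross-metathesis of the only unhindered terminal alkene with acrolein (E-selective); the 1,1-disubstituted and trisubstituted alkenes next to the quaternary carbon do not react.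

Step 6
Reactants: 13 (2E)-4-[(1R,4aS)-1,5,5-trimethyl-2-methylidene-1,2,3,4,4a,5,6,7-octahydronaphthalen-1-yl]but-2-enal
Product: 14 4-[(1R,2R,4aS)-1,2,5,5-tetramethyl-1,2,3,4,4a,5,6,7-octahydronaphthalen-1-yl]butanal
Conditions: H2 (1 atm), 5% Pt/C, EtOAc, 0 °C → rt, stopped after 2 equiv H2
Reagents that add atoms: none
Why: Heterogeneous hydrogenation reduces the enal C=C and the exocyclic methylene but not the hindered trisubstituted ring alkene; H2 is delivered to the face opposite the axial C-1 side chain, so the C-2 methyl ends equatorial and cis to the chain (2R), though this facial preference is a conformational prediction.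

Step 7
Reactants: 14 4-[(1R,2R,4aS)-1,2,5,5-tetramethyl-1,2,3,4,4a,5,6,7-octahydronaphthalen-1-yl]butanal; 15 allyl acetate
Product: 17 (2S)-2-{2-[(1R,2R,4aS)-1,2,5,5-tetramethyl-1,2,3,4,4a,5,6,7-octahydronaphthalen-1-yl]ethyl}pent-4-en-1-ol, via α-allyl aldehyde 16 (not isolated)
Conditions: allyl acetate, Pd(PPh3)4 (5 mol%), (R)-α,α-diphenylprolinol TMS ether (20 mol%), DMSO/DMF, −20 °C; then NaBH4, MeOH, −20 → 0 °C
Reagents that add atoms: allyl acetate (C=CCOC(C)=O)
Why: Enamine/π-allyl-palladium dual catalysis (Tsuji–Trost α-allylation of an aldehyde) in which the prolinol ether shields one enamine face so that allyl enters the Re face (2S), and in situ reduction prevents racemization; the polar mechanism is chosen because the ring alkene would trap a radical-cation (SOMO) intermediate.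

Step 8
Reactants: 18 3-methylbutan-1-amine; 19 2,5-dimethoxy-2,5-dihydrofuran
Product: 21 1-(3-methylbutyl)-1,5-dihydro-2H-pyrrol-2-one, via (Z)-but-2-enedial 20 (not isolated)
Conditions: 1 M aq HCl, rt; then NaHCO3
Reagents that add atoms: 2,5-dimethoxy-2,5-dihydrofuran (COC1C=CC(OC)O1)
Why: Acetal hydrolysis to the cis-enedial, condensation with the primary amine and redox-neutral tautomerization give the N-alkyl α,β-unsaturated γ-lactam (known lactam synthesis); no stereocentre.

Step 9
Reactants: 21 1-(3-methylbutyl)-1,5-dihydro-2H-pyrrol-2-one; 22 bromine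
Product: 24 3-bromo-1-(3-methylbutyl)-1,5-dihydro-2H-pyrrol-2-one, via trans-dibromolactam 23 (not isolated)
Conditions: Br2, CH2Cl2, 0 °C; then Et3N, 0 °C → rt
Reagents that add atoms: bromine (BrBr)
Why: Bromine addition then E1cB dehydrobromination (loss of the acidic α-H and the β-bromide) gives the α-bromo unsaturated lactam.

Step 10
Reactants: 17 (2S)-2-{2-[(1R,2R,4aS)-1,2,5,5-tetramethyl-1,2,3,4,4a,5,6,7-octahydronaphthalen-1-yl]ethyl}pent-4-en-1-ol; 25 9-borabicyclo[3.3.1]nonane; 24 3-bromo-1-(3-methylbutyl)-1,5-dihydro-2H-pyrrol-2-one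
Product: 27 3-{(4R)-4-(hydroxymethyl)-6-[(1R,2R,4aS)-1,2,5,5-tetramethyl-1,2,3,4,4a,5,6,7-octahydronaphthalen-1-yl]hexyl}-1-(3-methylbutyl)-1,5-dihydro-2H-pyrrol-2-one, via alkyl-9-BBN borane 26 (not isolated)
Conditions: 9-BBN (2.2 equiv), THF, 0 °C → rt; then 24, PdCl2(dppf) (5 mol%), AsPh3, Cs2CO3, DMF/H2O, rt → 40 °C
Reagents that add atoms: 3-bromo-1-(3-methylbutyl)-1,5-dihydro-2H-pyrrol-2-one (CC(C)CCN1CC=C(Br)C1=O)
Why: Anti-Markovnikov hydroboration of the terminal alkene only (the hindered ring alkene is inert to 9-BBN), then B-alkyl Suzuki–Miyaura coupling with the α-bromo enamide-type vinyl bromide; no stereocentre is touched (the CIP descriptor changes from S to R only because the priorities change).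

Step 11
Reactants: 27 3-{(4R)-4-(hydroxymethyl)-6-[(1R,2R,4aS)-1,2,5,5-tetramethyl-1,2,3,4,4a,5,6,7-octahydronaphthalen-1-yl]hexyl}-1-(3-methylbutyl)-1,5-dihydro-2H-pyrrol-2-one; 28 sulfur trioxide–pyridine complex
Product: 29 (2R)-2-{2-[(1R,2R,4aS)-1,2,5,5-tetramethyl-1,2,3,4,4a,5,6,7-octahydronaphthalen-1-yl]ethyl}-5-[1-(3-methylbutyl)-2-oxo-2,5-dihydro-1H-pyrrol-3-yl]pentyl hydrogen sulfate
Conditions: SO3·pyridine (3 equiv), pyridine, rt; then cold H+ ion exchange
Reagents that add atoms: sulfur trioxide–pyridine complex (O=S(=O)([O-])[n+]1ccccc1)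
Why: O-sulfation of the only hydroxyl group under basic conditions that leave the lactam and the ring alkene untouched.

## Compound list

1 | 3-ethoxy-2-methylcyclohex-2-en-1-one | CCOC1=C(C)C(=O)CCC1 | starting material
2 | 5-bromo-2-methylpent-2-ene | CC(C)=CCCBr | starting material
3 | rac-3-ethoxy-2-methyl-1-(4-methylpent-3-en-1-yl)cyclohex-2-en-1-ol | CCOC1=C(C)C(O)(CCC=C(C)C)CCC1 | intermediate (not isolated)
4 | 2-methyl-3-(4-methylpent-3-en-1-yl)cyclohex-2-en-1-one | CC1=C(CCC=C(C)C)CCCC1=O | intermediate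
5 | 2-methyl-3-(4-methylpent-3-en-1-yl)cyclohexa-1,3-dien-1-ol | OC1=C(C)C(CCC=C(C)C)=CCC1 | intermediate (not isolated)
6 | (4aS)-1,5,5-trimethyl-4,4a,5,6,7,8-hexahydronaphthalen-2(3H)-one | CC1=C2CCCC(C)(C)[C@@H]2CCC1=O | intermediate
7 | allyl bromide | C=CCBr | starting material
8 | potassium (4aS)-1,5,5-trimethyl-3,4,4a,5,6,7-hexahydronaphthalen-2-olate | [K+].[O-]C1=C(C)C2=CCCC(C)(C)[C@@H]2CC1 | intermediate (not isolated)
9 | (1S,4aS)-1,5,5-trimethyl-1-(prop-2-en-1-yl)-3,4,4a,5,6,7-hexahydronaphthalen-2(1H)-one | C=CC[C@@]1(C)C2=CCCC(C)(C)[C@@H]2CCC1=O | intermediate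
10 | methyltriphenylphosphonium bromide | C[P+](c1ccccc1)(c1ccccc1)c1ccccc1.[Br-] | starting material
11 | (1R,4aS)-1,5,5-trimethyl-2-methylidene-1-(prop-2-en-1-yl)-1,2,3,4,4a,5,6,7-octahydronaphthalene | C=CC[C@@]1(C)C2=CCCC(C)(C)[C@@H]2CCC1=C | intermediate
12 | acrolein | C=CC=O | starting material
13 | (2E)-4-[(1R,4aS)-1,5,5-trimethyl-2-methylidene-1,2,3,4,4a,5,6,7-octahydronaphthalen-1-yl]but-2-enal | O=C/C=C/C[C@@]1(C)C2=CCCC(C)(C)[C@@H]2CCC1=C | intermediate
14 | 4-[(1R,2R,4aS)-1,2,5,5-tetramethyl-1,2,3,4,4a,5,6,7-octahydronaphthalen-1-yl]butanal | O=CCCC[C@@]1(C)C2=CCCC(C)(C)[C@@H]2CC[C@H]1C | intermediate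
15 | allyl acetate | C=CCOC(C)=O | starting material
16 | (2S)-2-{2-[(1R,2R,4aS)-1,2,5,5-tetramethyl-1,2,3,4,4a,5,6,7-octahydronaphthalen-1-yl]ethyl}pent-4-enal | C=CC[C@H](CC[C@@]1(C)C2=CCCC(C)(C)[C@@H]2CC[C@H]1C)C=O | intermediate (not isolated)
17 | (2S)-2-{2-[(1R,2R,4aS)-1,2,5,5-tetramethyl-1,2,3,4,4a,5,6,7-octahydronaphthalen-1-yl]ethyl}pent-4-en-1-ol | C=CC[C@H](CC[C@@]1(C)C2=CCCC(C)(C)[C@@H]2CC[C@H]1C)CO | intermediate
18 | 3-methylbutan-1-amine | CC(C)CCN | starting material
19 | 2,5-dimethoxy-2,5-dihydrofuran | COC1C=CC(OC)O1 | starting material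
20 | (Z)-but-2-enedial | O=C/C=C\C=O | intermediate (not isolated)
21 | 1-(3-methylbutyl)-1,5-dihydro-2H-pyrrol-2-one | CC(C)CCN1CC=CC1=O | intermediate
22 | bromine | BrBr | starting material
23 | rac-trans-3,4-dibromo-1-(3-methylbutyl)pyrrolidin-2-one | CC(C)CCN1CC(Br)C(Br)C1=O | intermediate (not isolated)
24 | 3-bromo-1-(3-methylbutyl)-1,5-dihydro-2H-pyrrol-2-one | CC(C)CCN1CC=C(Br)C1=O | intermediate
25 | 9-borabicyclo[3.3.1]nonane (9-BBN) | B1C2CCCC1CCC2 | starting material
26 | 9-{(4R)-4-[(9-borabicyclo[3.3.1]nonan-9-yloxy)methyl]-6-[(1R,2R,4aS)-1,2,5,5-tetramethyl-1,2,3,4,4a,5,6,7-octahydronaphthalen-1-yl]hexyl}-9-borabicyclo[3.3.1]nonane | C1CC2CCCC(C1)B2CCC[C@H](CC[C@@]3(C)C4=CCCC(C)(C)[C@@H]4CC[C@H]3C)COB5C6CCCC5CCC6 | intermediate (not isolated)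
27 | 3-{(4R)-4-(hydroxymethyl)-6-[(1R,2R,4aS)-1,2,5,5-tetramethyl-1,2,3,4,4a,5,6,7-octahydronaphthalen-1-yl]hexyl}-1-(3-methylbutyl)-1,5-dihydro-2H-pyrrol-2-one | CC(C)CCN1CC=C(CCC[C@H](CC[C@@]2(C)C3=CCCC(C)(C)[C@@H]3CC[C@H]2C)CO)C1=O | intermediate
28 | sulfur trioxide–pyridine complex | O=S(=O)([O-])[n+]1ccccc1 | starting material
29 | (2R)-2-{2-[(1R,2R,4aS)-1,2,5,5-tetramethyl-1,2,3,4,4a,5,6,7-octahydronaphthalen-1-yl]ethyl}-5-[1-(3-methylbutyl)-2-oxo-2,5-dihydro-1H-pyrrol-3-yl]pentyl hydrogen sulfate | CC(C)CCN1CC=C(CCC[C@H](CC[C@@]2(C)C3=CCCC(C)(C)[C@@H]3CC[C@H]2C)COS(=O)(=O)O)C1=O | target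

## Step count and risks

Total steps: 11. Longest linear sequence: 9 (steps 1–7, 10, 11); steps 8–9 make the lactam partner.

**Step 2 (the proposed new cyclization).** It may give no turnover, the wrong closure, or low ee, and the product could racemize through its own dienol at C-4a. The fallback uses only known chemistry but cannot branch from a numbered intermediate: it sets out from commercial 3-methylcyclohex-2-en-1-one in place of 1, 2 and 4 and comes back to the route at 6. Copper-catalysed conjugate addition of MeMgBr with TMSCl trapping gives 3,3-dimethyl-1-(trimethylsilyloxy)cyclohex-1-ene F1. TiCl4-mediated Mukaiyama–Michael addition to pent-1-en-3-one gives racemic 3,3-dimethyl-2-(3-oxopentyl)cyclohexan-1-one F2. KOH/MeOH aldol condensation (Robinson annulation) gives the racemic enone F3, and Luche reduction gives the racemic cis-allylic alcohol F4. Lipase (Amano PS)/vinyl acetate kinetic resolution acetylates the (2R,4aS) enantiomer to the acetate F5, which is separated from the unreacted antipodal alcohol. Methanolysis (K2CO3, MeOH) gives the (2R,4aS)-alcohol F6, and MnO2 oxidation returns 6.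

**Step 3 (deconjugative allylation).** O-allylation, reaction at the wrong enolate, or base-mediated loss of the C-4a stereocentre under equilibrating alkoxide are possible. The fallback sets out from 6 and comes back at 9. Isopropenyl acetate with catalytic TsOH gives the heteroannular dienyl acetate F7 under acid. MeLi (2 equiv) in DME at 0 °C then releases the lithium dienolate regiospecifically with no equilibrating base present, and allyl bromide gives 9.

**Step 7 (amine/palladium α-allylation).** Catalyst N-allylation, modest ee, or racemization before reduction are possible. The fallback sets out from 14 and comes back at 17 by an all-polar enamine sequence. Michael addition to nitroethylene (5 mol% (R)-α,α-diphenylprolinol TMS ether, 3-nitrobenzoic acid, toluene, 3 °C) gives the γ-nitro aldehyde F8. In situ NaBH4 gives the nitro alcohol F9. A Nef reaction (NaOMe, then buffered aqueous TiCl3) gives the lactol F10, and Wittig methylenation with excess Ph3P=CH2 gives 17.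

## Further compounds

F1 | step 2 | 3,3-dimethyl-1-(trimethylsilyloxy)cyclohex-1-ene | CC1(C)CCCC(O[Si](C)(C)C)=C1
F2 | step 2 | rac-3,3-dimethyl-2-(3-oxopentyl)cyclohexan-1-one | CCC(=O)CCC1C(=O)CCCC1(C)C
F3 | step 2 | rac-1,5,5-trimethyl-4,4a,5,6,7,8-hexahydronaphthalen-2(3H)-one | CC1=C2CCCC(C)(C)C2CCC1=O
F4 | step 2 | rac-(2R*,4aS*)-1,5,5-trimethyl-2,3,4,4a,5,6,7,8-octahydronaphthalen-2-ol | CC1=C2CCCC(C)(C)C2CCC1O
F5 | step 2 | (2R,4aS)-1,5,5-trimethyl-2,3,4,4a,5,6,7,8-octahydronaphthalen-2-yl acetate | CC1=C2CCCC(C)(C)[C@@H]2CC[C@H]1OC(C)=O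
F6 | step 2 | (2R,4aS)-1,5,5-trimethyl-2,3,4,4a,5,6,7,8-octahydronaphthalen-2-ol | CC1=C2CCCC(C)(C)[C@@H]2CC[C@H]1O
F7 | step 3 | (4aS)-1,5,5-trimethyl-3,4,4a,5,6,7-hexahydronaphthalen-2-yl acetate | CC(=O)OC1=C(C)C2=CCCC(C)(C)[C@@H]2CC1
F8 | step 7 | (2S)-2-(2-nitroethyl)-4-[(1R,2R,4aS)-1,2,5,5-tetramethyl-1,2,3,4,4a,5,6,7-octahydronaphthalen-1-yl]butanal | O=[N+]([O-])CC[C@H](CC[C@@]1(C)C2=CCCC(C)(C)[C@@H]2CC[C@H]1C)C=O
F9 | step 7 | (2S)-2-(2-nitroethyl)-4-[(1R,2R,4aS)-1,2,5,5-tetramethyl-1,2,3,4,4a,5,6,7-octahydronaphthalen-1-yl]butan-1-ol | O=[N+]([O-])CC[C@H](CC[C@@]1(C)C2=CCCC(C)(C)[C@@H]2CC[C@H]1C)CO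
F10 | step 7 | (4S)-4-{2-[(1R,2R,4aS)-1,2,5,5-tetramethyl-1,2,3,4,4a,5,6,7-octahydronaphthalen-1-yl]ethyl}oxolan-2-ol | OC1C[C@H](CC[C@@]2(C)C3=CCCC(C)(C)[C@@H]3CC[C@H]2C)CO1
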